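**Retrosynthetic overview**
1. The target comes from its ring B silyl ether by fluoride cleavage. That ether is cut between ring A carbon C1' and the ketone carbon. The pieces are a ring A aryllithium and the complete E-4-silyloxycinnamoyl unit as its N-methoxy-N-methylamide, itself made by Horner-Wadsworth-Emmons olefination.
2. Enabling feature: the arm C3'-CH=CH-C(CH3)2OH is cis and sits between the hydroxyls on C2' and C4'. Arm plus one of these oxygens is therefore the pyranone ring (O1, C2, C3, C4, C4a, C8a) of 5-hydroxy-7-methoxycoumarin whose lactone carbon C2 has taken up two methyl groups. Once that ring is open, ring A has a mirror plane through C3' and C6'-OCH3, so C1' and C5' are one and the same position.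
3. Key step, one flask: a bromocoumarin is treated with MeLi (lactone to Z-alkenyl tertiary alkoxide plus second phenoxide), then t-BuLi (C-Br to C-Li), then the amide (C1'-C=O bond). Three C-C bonds, the Z-alkene, the carbinol, both free ring A oxygens and the whole chalcone skeleton arise before anything is isolated, and the carbinol exists before the ketone does.
4. Rings: rings A and B are bought (in 5,7-dihydroxycoumarin and in the silyloxybenzaldehyde). No ring is formed; the only ring event is the opening of the temporary pyranone ring in the key step.

Key step: step 4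

Assumption: chalcone numbering is used (ring A = C1'-C6', with C1' on the carbonyl and C6' bearing OCH3; side chain C1''-C3''; ring B = the 4-hydroxyphenyl ring), and the three starting materials are taken as purchasable.

**Step 1**
Reactants: 1 5,7-dihydroxycoumarin
Product: 2 5-hydroxy-7-methoxycoumarin
Conditions: MeI (1.0 equiv), K2CO3 (1.0 equiv), acetone, rt
Reagents that add atoms: methyl iodide, `CI`
Why: Williamson ether synthesis on the mono-anion, in which the 7-OH (para to C4a, conjugated through C4=C3 with the lactone carbonyl, unhindered) is the more acidic and more accessible phenol, whereas the 5-OH lies peri to C4-H, so O7 should be alkylated first.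

**Step 2**
Reactants: 2 5-hydroxy-7-methoxycoumarin
Product: 3 8-bromo-5-hydroxy-7-methoxycoumarin
Conditions: NBS (1.0 equiv), MeCN, -10 to 0 °C, dark
Reagents that add atoms: N-bromosuccinimide, `O=C1CCC(=O)N1Br`
Why: Electrophilic aromatic bromination should go para to the free 5-OH and ortho to the 7-OCH3 (C8) while the electron-poor C3=C4 bond stays untouched, one equivalent at low temperature should hold it at the monobromide, and attack at C6 instead would do no harm because C6 and C8 become the same ring A carbon in step 4.

**Step 3**
Reactants: 4 4-(tert-butyldimethylsilyloxy)benzaldehyde, 5 diethyl [2-(methoxy(methyl)amino)-2-oxoethyl]phosphonate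
Product: 6 (E)-3-[4-(tert-butyldimethylsilyloxy)phenyl]-N-methoxy-N-methylprop-2-enamide
Conditions: NaH (1.1 equiv), THF, 0 °C to rt
Reagents that add atoms: none
Why: Horner-Wadsworth-Emmons olefination of an aromatic aldehyde with a stabilised phosphonate anion should give the E-enamide through the reversibly formed, more stable trans-oxaphosphetane, and the aryl silyl ether tolerates the phosphonate anion.

**Step 4**
Reactants: 3 8-bromo-5-hydroxy-7-methoxycoumarin, 6 (E)-3-[4-(tert-butyldimethylsilyloxy)phenyl]-N-methoxy-N-methylprop-2-enamide
Product: 10 4-O-TBS ether of the target, via trilithium bromotriolate 7 (not isolated), via ring A aryllithium 8 (not isolated), via tetrahedral amide adduct 9 (not isolated)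
Conditions: MeLi (3.2 equiv), THF, -78 to 0 °C; t-BuLi (2.0 equiv), -78 °C; 6 (1.1 equiv), -78 to -20 °C; sat. aq NH4Cl, -20 °C; Et3N-washed silica
Reagents that add atoms: methyllithium, `[Li]C`
Why: MeLi first takes the 5-OH proton and then adds twice to the lactone carbonyl C2 (ester-to-tertiary-alcohol addition, closest known case the opening of coumarins by MeLi or MeMgX to cis-2-(3-hydroxy-3-methylbut-1-enyl)phenols), which expels O1 as the second phenoxide and gives 7. MeLi is a poor partner for bromine-lithium exchange, as its routine use for deprotonating bromoarenes before an exchange shows, so the C-Br bond waits for t-BuLi, whose exchange is made irreversible by the second equivalent destroying t-BuBr, and 8 results. 8, an aryllithium flanked by OCH3 and OLi, adds to the carbonyl of 6 (Weinreb ketone synthesis, known for chalcones from cinnamoyl N-methoxy-N-methylamides), and the lithium chelate 9 keeps the ketone masked until the cold quench, so that no second addition, conjugate addition or oxa-Michael closure can follow. No ring is closed and no lasting stereocentre is set: the temporary pyranone ring is opened, the Z geometry of C1''=C2'' is the endocyclic cis C3=C4 bond of the coumarin carried over, and the E enone comes unchanged from 6. The selectivities needed are chemoselectivity in time (carbinol before ketone, secured by the order of addition and by the all-anionic, proton-free medium in which the acid-labile Z-allylic alcohol cannot close to a chromene) and site selectivity on ring A, which the substrate makes void because the opening creates the mirror plane through C3' and C6'.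

**Step 5**
Reactants: 10 4-O-TBS ether of the target
Product: 11 target
Conditions: TBAF (1.1 equiv), AcOH (1.1 equiv), THF, 0 °C; pH 7 buffer work-up; Et3N-washed silica
Reagents that add atoms: none
Why: Fluoride-induced cleavage of the aryl silyl ether (Si-F bond formation) in a buffered medium should be too weakly acidic to ionise the tertiary allylic alcohol and too weakly basic for oxa-Michael closure to the flavanone, and it touches neither olefin geometry.

**Compound list**
1 | 5,7-dihydroxycoumarin | `Oc1cc(O)c2C=CC(=O)Oc2c1` | starting material
2 | 5-hydroxy-7-methoxycoumarin | `COc1cc(O)c2C=CC(=O)Oc2c1` | intermediate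
3 | 8-bromo-5-hydroxy-7-methoxycoumarin | `COc1cc(O)c2C=CC(=O)Oc2c1Br` | intermediate
4 | 4-(tert-butyldimethylsilyloxy)benzaldehyde | `O=Cc1ccc(O[Si](C)(C)C(C)(C)C)cc1` | starting material
5 | diethyl [2-(methoxy(methyl)amino)-2-oxoethyl]phosphonate | `CCOP(=O)(CC(=O)N(C)OC)OCC` | starting material
6 | (E)-3-[4-(tert-butyldimethylsilyloxy)phenyl]-N-methoxy-N-methylprop-2-enamide | `CON(C)C(=O)/C=C/c1ccc(O[Si](C)(C)C(C)(C)C)cc1` | intermediate
7 | trilithium salt of 4-bromo-2-[(Z)-3-hydroxy-3-methylbut-1-enyl]-5-methoxybenzene-1,3-diol | `COc1cc([O-])c(/C=C\C(C)(C)[O-])c([O-])c1Br.[Li+].[Li+].[Li+]` | intermediate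
8 | 4-lithio analogue of 7 (C-Li in place of C-Br) | `COc1cc([O-])c(/C=C\C(C)(C)[O-])c([O-])c1[Li].[Li+].[Li+].[Li+]` | intermediate
9 | tetralithium tetrahedral adduct of 8 and 6 (carbinolamine carbon unassigned, transient) | `COc1cc([O-])c(/C=C\C(C)(C)[O-])c([O-])c1C([O-])(N(C)OC)/C=C/c1ccc(O[Si](C)(C)C(C)(C)C)cc1.[Li+].[Li+].[Li+].[Li+]` | intermediate
10 | (E)-3-[4-(tert-butyldimethylsilyloxy)phenyl]-1-{2,4-dihydroxy-3-[(Z)-3-hydroxy-3-methylbut-1-enyl]-6-methoxyphenyl}prop-2-en-1-one | `COc1cc(O)c(/C=C\C(C)(C)O)c(O)c1C(=O)/C=C/c1ccc(O[Si](C)(C)C(C)(C)C)cc1` | intermediate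
11 | (E)-1-{2,4-dihydroxy-3-[(Z)-3-hydroxy-3-methylbut-1-enyl]-6-methoxyphenyl}-3-(4-hydroxyphenyl)prop-2-en-1-one | `COc1cc(O)c(/C=C\C(C)(C)O)c(O)c1C(=O)/C=C/c1ccc(O)cc1` | target

**Step count:** 5 steps in total. The longest linear sequence is 4 steps (steps 1, 2, 4, 5).

**Steps most likely to fail**

Step 4.
- What may go wrong: the bromine-lithium exchange may stall on a sparingly soluble trilithium salt. The aryllithium may be protonated, or may attack the N-O bond of the amide instead of its carbonyl. MeLi may add in part to C4 or enolise the intermediate Z-enone.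
- Fallback: it gives up halogen and lithium altogether. It sets out from 2 and comes back at 11.
- (E)-4-acetoxycinnamoyl chloride F1 is prepared from commercial (E)-4-acetoxycinnamic acid and oxalyl chloride.
- 2 is opened with MeMgBr (3.2 equiv, THF, then solvent change to toluene) to the tris(bromomagnesium) salt of 2-[(Z)-3-hydroxy-3-methylbut-1-enyl]-5-methoxybenzene-1,3-diol F2.
- F1 is then delivered inside the magnesium phenolate chelate to the ortho carbon. This is the metal-template ortho-acylation of bromomagnesium phenolates with cinnamoyl chlorides, a known direct entry to 2'-hydroxychalcones.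
- The ring proton is taken up by the tertiary alkoxide, and the equivalence of C1' and C5' again removes the site question.
- This should give the target's 4-O-acetate F3, and K2CO3 in MeOH at 0 °C frees 11.

Step 1.
- What may go wrong: poor discrimination between the two phenols, or double methylation.
- Fallback: it replaces selective alkylation by selective unmasking. It sets out from 1 and comes back at 2.
- Ac2O in pyridine gives 5,7-diacetoxycoumarin F4.
- PhSH and imidazole in N-methylpyrrolidone at 0 °C remove the more activated and less hindered 7-acetate to give 5-acetoxy-7-hydroxycoumarin F5.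
- MeI with K2CO3 in acetone then has only one phenol to alkylate and gives 5-acetoxy-7-methoxycoumarin F6.
- K2CO3 in MeOH followed by neutralisation gives 2.

Step 5.
- What may go wrong: loss of water from the Z-allylic tertiary alcohol with closure onto a neighbouring phenol oxygen, or base-induced oxa-Michael closure of the 2'-OH onto the enone, during desilylation or chromatography.
- Fallback: it removes the protecting group before the sensitive functions exist. It sets out from 6 and comes back at 11.
- TBAF in THF converts 6 into (E)-3-(4-hydroxyphenyl)-N-methoxy-N-methylprop-2-enamide F7.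
- MeLi (1.0 equiv, THF, -78 °C) turns F7 into its lithium phenoxide F8.
- F8 is added in place of 6 to the aryllithium 8 generated as in step 4, with warming to 0 °C because the phenoxide lowers the electrophilicity of the amide.
- The NH4Cl quench then releases 11 directly.

**Further compounds**
F1 | step 4 | (E)-4-acetoxycinnamoyl chloride | `CC(=O)Oc1ccc(/C=C/C(=O)Cl)cc1`
F2 | step 4 | tris(bromomagnesium) salt of 2-[(Z)-3-hydroxy-3-methylbut-1-enyl]-5-methoxybenzene-1,3-diol | `COc1cc(O[Mg]Br)c(/C=C\C(C)(C)O[Mg]Br)c(O[Mg]Br)c1`
F3 | step 4 | 4-O-acetate of the target | `COc1cc(O)c(/C=C\C(C)(C)O)c(O)c1C(=O)/C=C/c1ccc(OC(C)=O)cc1`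
F4 | step 1 | 5,7-diacetoxycoumarin | `CC(=O)Oc1cc(OC(C)=O)c2C=CC(=O)Oc2c1`
F5 | step 1 | 5-acetoxy-7-hydroxycoumarin | `CC(=O)Oc1cc(O)cc2OC(=O)C=Cc12`
F6 | step 1 | 5-acetoxy-7-methoxycoumarin | `COc1cc(OC(C)=O)c2C=CC(=O)Oc2c1`
F7 | step 5 | (E)-3-(4-hydroxyphenyl)-N-methoxy-N-methylprop-2-enamide | `CON(C)C(=O)/C=C/c1ccc(O)cc1`
F8 | step 5 | lithium 4-[(E)-3-(methoxy(methyl)amino)-3-oxoprop-1-enyl]phenolate | `CON(C)C(=O)/C=C/c1ccc([O-])cc1.[Li+]`
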